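**The decision.** As the chemist charging the next flask, you must choose whether to double the saturation of the gas (delta), double its transfer (eta), or leave the gas as it is.

| flask | starting material | gas phase | protic impurity | remark | time |
|---|---|---|---|---|---|
| Thursday's | 7.5 mM | 0.52 mM (held) | 0.30 mM | run made earlier |  |
| Wednesday's | 30 mM | 0.52 mM (held) | 0.30 mM | run made earlier |  |
| Friday's | 15 mM | 0.52 mM (held) | 0.45 mM | run made earlier |  |
| flask | 15 mM | 0.52 mM (held) | 0.300 mM |  | 6.0 min |

| run | time / min | target / % | starting material / % |
|---|---|---|---|
| Thursday's | 0.417 | 4.6 | 95.0 |
| Thursday's | 0.667 | 7.3 | 91.5 |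
| Thursday's | 0.833 | 9.7 | 88.6 |
| Thursday's | 1.33 | 14.2 | 81.7 |
| Thursday's | 2.00 | 17.3 | 73.8 |
| Thursday's | 3.00 | 17.0 | 65.5 |
| Thursday's | 5.00 | 16.1 | 52.8 |
| Wednesday's | 0.667 | 3.1 | 96.1 |
| Wednesday's | 1.33 | 7.1 | 87.9 |
| Wednesday's | 2.00 | 8.2 | 82.7 |
| Wednesday's | 3.00 | 8.5 | 73.1 |
| Wednesday's | 4.00 | 8.7 | 65.5 |
| Wednesday's | 5.00 | 9.8 | 57.8 |
| Friday's | 0.417 | 3.4 | 96.8 |
| Friday's | 0.667 | 5.7 | 93.5 |
| Friday's | 1.33 | 10.1 | 85.6 |
| Friday's | 2.50 | 12.8 | 73.6 |
| Friday's | 5.00 | 12.9 | 55.9 |

(scatter of a reading: 0.5 percentage points)

- percentages count the starting material that a species holds: one side product counts as two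
- at the start none of the gas is dissolved
- the earlier runs were read with a standard deviation of 0.5 percentage points
- on the list of suspects stand: gas phase <-> dissolved gas; starting material + dissolved gas <-> target; dissolved gas + target -> over-reacted product; starting material + target -> side product; dissolved gas + protic impurity -> quenched reagent

- amount of target at 6.0 min, in percent of the starting material charged
- the change that raises the amount of target at 6.0 min, in percent of the starting material charged most ("none" if none brings more than 2 percentage points) (delta / eta / none)
- amount of target at 6.0 min, in percent of the starting material charged, after eta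

- delta: doubling the saturation concentration of gas phase, all else as stated
- eta: doubling the transfer coefficient of the gas phase, all else as stated

**The ratio.** Once target stops climbing, its making and its loss balance, a quasi-steady state. Friday's last reading, at this flask's charge, gives the plateau ratio, target over starting material, of 0.231. The ratio read 0.305 on Thursday and 0.170 on Wednesday, so it falls as the charge rises. Friday's extra protic impurity, 0.150 mM, is far less than the charge of 15 mM, so I carry the ratio over unchanged.

**My reckoning.** Friday's starting material decayed at 0.110 min⁻¹ between its last two readings, which leaves 50.1% at 6.0 min. Multiplied by the ratio, that is 11.6% of target. Thursday's, Wednesday's and Friday's runs held the gas at 0.52 mM, so they do not show what more gas does to the ratio. More gas may raise the ratio, yet it may also take starting material faster; these pull against each other, so I expect no gain of 2 percentage points and leave the gas alone.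

**The forecast.** The forecast stands a little higher than mine at 12.4%, names none as the best change and gives 12.2% after eta, saying "Faster transfer changes little".

**The result.** The flask gives 12.1%, and the best change is none: delta brings −0.58 points, and eta brings 0.063 points, for 12.2%.

    gas phase ⇌ dissolved gas, rate k1*(csat - [dissolved gas]) (kL = 0.110 s⁻¹)
    starting material + dissolved gas ⇌ target (K = 950 M⁻¹, k = 13.0 M⁻¹ s⁻¹)
    dissolved gas + target → over-reacted product (k = 12.0 M⁻¹ s⁻¹)
    starting material + target → side product (k = 0.280 M⁻¹ s⁻¹)
    dissolved gas + protic impurity → quenched reagent (k = 1200 M⁻¹ s⁻¹)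

At 6.00 min in this flask, target is made at 0.828 of the rate at which it is used up, each step taken net, so the balance is near. The flask's ratio there is 0.246, against the 0.231 read on Friday.

**A later reading.** Read the same flask at 25 min. The same decay leaves 6.19% of starting material, and the ratio 0.231 gives 1.43% of target, while Thursday's 0.305, from a more dilute solution, gives 1.89%. The computed flask holds 2.43% of target beside 7.0% of starting material, a ratio of 0.347, with 0.485 mM of dissolved gas against 0.359 mM at 6.00 min.

The earlier runs and the new flask were computed with made-up constants; the scatter is artificial.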